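**Plan**

- Cuts, in retrosynthetic order: the two O–Si bonds; then C4'–C5' of the side chain (C1' is the CH2 on C2 of the chroman), which gives the C37 acid 15 (as N-acyloxyphthalimide 16) and the chroman (E)-2-iodoalk-2-ene 29; then C21'–C22' of the skipped diene (alkyne 5 + bromo ester 12); then C2'–C3' and the O1–C2 / CH2–CO bonds of the chroman piece.
- Enabling feature: in the all-E 1,5-diene repeat, C5' is a primary carbon homoallylic to C7'=C8', and C4' carries only CH3 and the C3'=C4' double bond. C5' can therefore be a non-stabilised, non-cyclising radical from a 4-enoic acid, and C4' a geometrically defined alkenyl iodide.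
- Forward: farnesol gives the (S)-propargylic silyl ether 5; geranylgeraniol gives the two-carbon-extended, ω-brominated ester 12; 5 and 12 are joined by hydrozirconation/Pd allylation and taken to 16. 2,3-Dimethylhydroquinone and methyl vinyl ketone give alkenyl phenol 22, whose dihydropyran ring is closed enantioselectively, then alkyne 27 and iodide 29. 16 and 29 are joined by nickel-electrocatalytic decarboxylative alkenylation, then desilylated.
- Stereochemistry: C24' (S) from Sharpless epoxidation of farnesol; C2 (S) from ligand-controlled oxypalladation; E alkenes carried over from farnesol and geranylgeraniol, from two syn-hydrozirconations (C22'=C23', C3'=C4') and from E-selective SeO2 oxidation (C19'=C20').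

Key step: step 21

Assumption: the target is read as 2S at the chroman carbon and 24'S at the carbinol; the (R,R)-antipode of the BOXAX ligand is taken to give the 2R acetate 23 (mirror image of the pairing used for the natural 2R tocopherol series), and the ligand antipode is exchanged if the first run shows the opposite sense.

**Route**

Step 1
Reactants: 1 (2E,6E)-farnesol
Product: 2 (2S,3S)-2,3-epoxyfarnesol
Conditions: Ti(OiPr)4 (10 mol %), L-(+)-diethyl tartrate (12 mol %), t-BuOOH, 4 Å molecular sieves, CH2Cl2, −20 °C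
Reagents that add atoms: tert-butyl hydroperoxide, CC(C)(C)OO
Why: Sharpless asymmetric epoxidation is directed by the allylic hydroxyl, so only the C2=C3 alkene reacts, and the L-(+)-tartrate–titanium complex should deliver oxygen to the face that gives the 2S,3S epoxide, which fixes the future carbinol carbon (C3 of farnesol, C24' of the target).

Step 2
Reactants: 2 (2S,3S)-2,3-epoxyfarnesol
Product: 3 (2S,3R)-3-(chloromethyl)-2-[(3E)-4,8-dimethylnona-3,7-dien-1-yl]-2-methyloxirane
Conditions: PPh3, CCl4, NaHCO3, reflux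
Reagents that add atoms: carbon tetrachloride, ClC(Cl)(Cl)Cl
Why: The Appel reaction under buffered conditions replaces the primary hydroxyl by SN2 at C1 without touching the oxirane, and the descriptor at the oxirane CH changes only because chlorine raises the priority of the CH2 group.

Step 3
Reactants: 3 (2S,3R)-3-(chloromethyl)-2-[(3E)-4,8-dimethylnona-3,7-dien-1-yl]-2-methyloxirane
Product: 4 (3S,6E)-3,7,11-trimethyldodeca-6,10-dien-1-yn-3-ol
Conditions: n-BuLi (3.3 equiv), THF, −40 → −20 °C; aq. NH4Cl
Reagents that add atoms: none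
Why: Base-induced eliminative opening of a 2,3-epoxy chloride (deprotonation at the CH2Cl carbon, β-elimination that breaks the secondary C–O bond, then dehydrochlorination to the alkynide) is an established route to propargylic alcohols, and the tertiary C–O bond is never broken, so the S centre is retained.

Step 4
Reactants: 4 (3S,6E)-3,7,11-trimethyldodeca-6,10-dien-1-yn-3-ol
Product: 5 triethyl{[(3S,6E)-3,7,11-trimethyldodeca-6,10-dien-1-yn-3-yl]oxy}silane
Conditions: Et3SiOTf, 2,6-lutidine, CH2Cl2, −78 → 0 °C
Reagents that add atoms: triethylsilyl trifluoromethanesulfonate, CC[Si](CC)(CC)OS(=O)(=O)C(F)(F)F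
Why: Silylation with a silyl triflate and 2,6-lutidine is the standard way to protect a hindered tertiary alcohol, and the ether masks the O–H during hydrozirconation and the later radical coupling.

Step 5
Reactants: 6 (2E,6E,10E)-geranylgeraniol
Product: 7 (2E,6E,10E)-geranylgeranyl bromide
Conditions: PBr3, Et2O, −10 → 0 °C
Reagents that add atoms: phosphorus tribromide, BrP(Br)Br
Why: Conversion of a primary allylic alcohol into the bromide with PBr3 at low temperature proceeds by SN2 at the primary carbon and keeps all three E alkenes.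

Step 6
Reactants: 7 (2E,6E,10E)-geranylgeranyl bromide; 8 methyl acetate
Product: 10 methyl (4E,8E,12E)-5,9,13,17-tetramethyloctadeca-4,8,12,16-tetraenoate, via lithium enolate 9 (not isolated)
Conditions: LiN(iPr)2, THF, −78 °C; then 7, DMPU, −78 → −40 °C
Reagents that add atoms: none
Why: C-alkylation of a lithium ester enolate with a reactive primary allylic bromide (SN2) should give the 4-enoic ester, with the 4E alkene carried over unchanged from 7.

Step 7
Reactants: 10 methyl (4E,8E,12E)-5,9,13,17-tetramethyloctadeca-4,8,12,16-tetraenoate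
Product: 11 methyl (4E,8E,12E,16E)-18-hydroxy-5,9,13,17-tetramethyloctadeca-4,8,12,16-tetraenoate
Conditions: SeO2 (0.3 equiv), t-BuOOH (2 equiv), salicylic acid (0.1 equiv), CH2Cl2, 0 °C → rt, stopped at partial conversion
Reagents that add atoms: tert-butyl hydroperoxide, CC(C)(C)OO
Why: Selenium dioxide allylic oxidation (ene reaction, then [2,3]-sigmatropic shift) should prefer the most accessible and electron-rich alkene, the terminal isopropylidene, and by its known preference for the E-methyl group give the 16E primary allylic alcohol.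

Step 8
Reactants: 11 methyl (4E,8E,12E,16E)-18-hydroxy-5,9,13,17-tetramethyloctadeca-4,8,12,16-tetraenoate
Product: 12 methyl (4E,8E,12E,16E)-18-bromo-5,9,13,17-tetramethyloctadeca-4,8,12,16-tetraenoate
Conditions: CBr4, PPh3, CH2Cl2, −20 → 0 °C
Reagents that add atoms: carbon tetrabromide, BrC(Br)(Br)Br
Why: The Appel bromination of a primary allylic alcohol is neutral and cold, so the ester and the E alkenes should survive and no allylic transposition is expected.

Step 9
Reactants: 5 triethyl{[(3S,6E)-3,7,11-trimethyldodeca-6,10-dien-1-yn-3-yl]oxy}silane; 12 methyl (4E,8E,12E,16E)-18-bromo-5,9,13,17-tetramethyloctadeca-4,8,12,16-tetraenoate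
Product: 14 methyl (4E,8E,12E,16E,19E,21S,24E)-5,9,13,17,21,25,29-heptamethyl-21-[(triethylsilyl)oxy]triaconta-4,8,12,16,19,24,28-heptaenoate, via alkenylzirconocene chloride 13 (not isolated)
Conditions: Cp2Zr(H)Cl (1.3 equiv), THF, rt; then 12, ZnCl2 (20 mol %), Pd(PPh3)4 (5 mol %), rt
Reagents that add atoms: none
Why: syn-Hydrozirconation of the terminal alkyne places zirconium on the terminal carbon and sets the 19E alkene, and the zinc-assisted, palladium-catalysed alkenyl–allyl coupling (Negishi-type) should join it to the primary terminus of the π-allyl from 12 with retention of both alkene geometries, the carbinol centre being untouched.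

Step 10
Reactants: 14 methyl (4E,8E,12E,16E,19E,21S,24E)-5,9,13,17,21,25,29-heptamethyl-21-[(triethylsilyl)oxy]triaconta-4,8,12,16,19,24,28-heptaenoate
Product: 15 (4E,8E,12E,16E,19E,21S,24E)-5,9,13,17,21,25,29-heptamethyl-21-[(triethylsilyl)oxy]triaconta-4,8,12,16,19,24,28-heptaenoic acid
Conditions: LiOH·H2O, THF/MeOH/H2O, rt; then cold 0.5 M HCl to pH 4
Reagents that add atoms: lithium hydroxide, [Li+].[OH-]
Why: Saponification of an unhindered methyl ester is mild enough to leave the tertiary silyl ether and the skipped diene alone.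

Step 11
Reactants: 15 (4E,8E,12E,16E,19E,21S,24E)-5,9,13,17,21,25,29-heptamethyl-21-[(triethylsilyl)oxy]triaconta-4,8,12,16,19,24,28-heptaenoic acid
Product: 16 1,3-dioxoisoindolin-2-yl (4E,8E,12E,16E,19E,21S,24E)-5,9,13,17,21,25,29-heptamethyl-21-[(triethylsilyl)oxy]triaconta-4,8,12,16,19,24,28-heptaenoate
Conditions: N-hydroxyphthalimide, N,N'-diisopropylcarbodiimide, DMAP (10 mol %), CH2Cl2, rt
Reagents that add atoms: N-hydroxyphthalimide, O=C1c2ccccc2C(=O)N1O
Why: Carbodiimide (Steglich-type) esterification gives the redox-active ester that will release the C5' radical on one-electron reduction.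

Step 12
Reactants: 17 2,3-dimethylhydroquinone; 18 methyl vinyl ketone
Product: 19 rac-2-methoxy-2,7,8-trimethylchroman-6-ol
Conditions: HC(OMe)3, MeOH, H2SO4 (cat.), 0 °C → rt
Reagents that add atoms: trimethyl orthoformate, COC(OC)OC
Why: Acid-catalysed Friedel–Crafts-type conjugate addition of the hydroquinone (its two free ring positions are equivalent) to the enone, then hemiketalisation and orthoformate-driven ketalisation, should close the dihydropyran ring as a mixed ketal and so tell the two phenols apart.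

Step 13
Reactants: 19 rac-2-methoxy-2,7,8-trimethylchroman-6-ol
Product: 20 rac-[(2-methoxy-2,7,8-trimethylchroman-6-yl)oxy]tri(propan-2-yl)silane
Conditions: iPr3SiCl, imidazole, DMF, rt → 40 °C
Reagents that add atoms: triisopropylsilyl chloride, CC(C)[Si](Cl)(C(C)C)C(C)C
Why: Silylation of the only free phenol gives a robust aryl silyl ether that should last through base, hydride, acetylide and zirconium chemistry and be removed by fluoride at the end.

Step 14
Reactants: 20 rac-[(2-methoxy-2,7,8-trimethylchroman-6-yl)oxy]tri(propan-2-yl)silane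
Product: 21 rac-2,7,8-trimethyl-6-[(triisopropylsilyl)oxy]chroman-2-ol
Conditions: 1 M aq. HCl, acetone, rt
Reagents that add atoms: water, O
Why: Mild acid hydrolysis of the mixed ketal gives the lactol, which is the ring tautomer of the 4-arylbutan-2-one needed for olefination.

Step 15
Reactants: 21 rac-2,7,8-trimethyl-6-[(triisopropylsilyl)oxy]chroman-2-ol
Product: 22 2,3-dimethyl-6-(3-methylbut-3-en-1-yl)-4-[(triisopropylsilyl)oxy]phenol
Conditions: Ph3PCH3Br (3.2 equiv), KN(SiMe3)2 (3.0 equiv), THF, 0 → 60 °C
Reagents that add atoms: methyltriphenylphosphonium bromide, C[P+](c1ccccc1)(c1ccccc1)c1ccccc1.[Br-]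
Why: Wittig methylenation captures the open-chain keto phenoxide in equilibrium with the lactol, and the phenoxide cannot add back to the unactivated 1,1-disubstituted alkene.

Step 16
Reactants: 22 2,3-dimethyl-6-(3-methylbut-3-en-1-yl)-4-[(triisopropylsilyl)oxy]phenol
Product: 23 methyl 2-[(2R)-2,7,8-trimethyl-6-[(triisopropylsilyl)oxy]chroman-2-yl]acetate
Conditions: Pd(OCOCF3)2 (5 mol %), (R,R)-Bn-BOXAX [2,2'-bis((4R)-4-benzyl-4,5-dihydrooxazol-2-yl)-1,1'-binaphthyl] (20 mol %), p-benzoquinone (4 equiv), CO (1 atm), MeOH, rt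
Reagents that add atoms: carbon monoxide, [C-]#[O+]; methanol, CO
Why: In this enantioselective domino Wacker cyclisation–methoxycarbonylation, divalent palladium held by the C2-symmetric bis(oxazoline) activates the 1,1-disubstituted alkene for 6-exo attack of the phenol oxygen on one enantioface, which closes the dihydropyran ring and sets C2, and the neopentyl-type alkylpalladium, having no β-hydrogen, inserts CO and is methanolysed.

Step 17
Reactants: 23 methyl 2-[(2R)-2,7,8-trimethyl-6-[(triisopropylsilyl)oxy]chroman-2-yl]acetate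
Product: 24 2-[(2R)-2,7,8-trimethyl-6-[(triisopropylsilyl)oxy]chroman-2-yl]ethan-1-ol
Conditions: iBu2AlH (2.5 equiv), CH2Cl2, −78 → 0 °C; aq. potassium sodium tartrate
Reagents that add atoms: none
Why: Hydride reduction of the ester to the primary alcohol with iBu2AlH spares the aryl silyl ether and does not involve the quaternary centre.

Step 18
Reactants: 24 2-[(2R)-2,7,8-trimethyl-6-[(triisopropylsilyl)oxy]chroman-2-yl]ethan-1-ol
Product: 25 {[(2R)-2-(2-iodoethyl)-2,7,8-trimethylchroman-6-yl]oxy}tri(propan-2-yl)silane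
Conditions: I2, PPh3, imidazole, CH2Cl2, 0 °C → rt
Reagents that add atoms: iodine, [I][I]
Why: Appel-type iodination converts the primary alcohol into the iodide by SN2 under neutral conditions.

Step 19
Reactants: 25 {[(2R)-2-(2-iodoethyl)-2,7,8-trimethylchroman-6-yl]oxy}tri(propan-2-yl)silane; 26 1-propynyllithium
Product: 27 {[(2S)-2,7,8-trimethyl-2-(pent-3-yn-1-yl)chroman-6-yl]oxy}tri(propan-2-yl)silane
Conditions: THF/DMPU, −20 °C → rt
Reagents that add atoms: none
Why: SN2 alkylation of a lithium acetylide with a primary iodide in a dipolar cosolvent installs the methylalkyne; the centre is untouched and its descriptor changes from R to S only because the ring branch now outranks the chain.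

Step 20
Reactants: 27 {[(2S)-2,7,8-trimethyl-2-(pent-3-yn-1-yl)chroman-6-yl]oxy}tri(propan-2-yl)silane
Product: 29 {[(2S)-2-[(3E)-4-iodopent-3-en-1-yl]-2,7,8-trimethylchroman-6-yl]oxy}tri(propan-2-yl)silane, via alkenylzirconocene chloride 28 (not isolated)
Conditions: Cp2Zr(H)Cl (2.5 equiv), THF, 50 °C; then I2, 0 °C
Reagents that add atoms: iodine, [I][I]
Why: syn-Hydrozirconation of the 2-alkyne with excess Cp2Zr(H)Cl under equilibrating conditions should place zirconium on the less hindered, methyl-bearing carbon, and iodinolysis with retention gives the (E)-2-iodoalk-2-ene that carries the geometry of the future C3'=C4' alkene.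

Step 21
Reactants: 16 1,3-dioxoisoindolin-2-yl (4E,8E,12E,16E,19E,21S,24E)-5,9,13,17,21,25,29-heptamethyl-21-[(triethylsilyl)oxy]triaconta-4,8,12,16,19,24,28-heptaenoate; 29 {[(2S)-2-[(3E)-4-iodopent-3-en-1-yl]-2,7,8-trimethylchroman-6-yl]oxy}tri(propan-2-yl)silane
Product: 30 bis-silyl ether of the target: triethyl{[(6E,10S,11E,14E,18E,22E,26E,30E)-2,6,10,14,18,22,26,30-octamethyl-33-[(2S)-2,7,8-trimethyl-6-[(triisopropylsilyl)oxy]chroman-2-yl]tritriaconta-2,6,11,14,18,22,26,30-octaen-10-yl]oxy}silane
Conditions: 16 (1.5 equiv), 29 (1.0 equiv), NiCl2·6H2O (10 mol %), 2,2'-bipyridine (10 mol %), AgNO3 (0.3 equiv), LiCl, DMF, Mg anode, reticulated vitreous carbon cathode, constant current (about 2.5 F/mol), 0 °C → rt, Ar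
Reagents that add atoms: none
Why: Cathodic reduction generates low-valent nickel–bipyridine, which inserts into the C–I bond of 29 to give an alkenylnickel species, while single-electron reduction of the N-acyloxyphthalimide 16 (at the silver-coated cathode or by low-valent nickel) fragments it to phthalimide anion, CO2 and the primary radical at C5'; the radical is captured at nickel and reductive elimination from the resulting trivalent nickel forms the C4'–C5' bond, the magnesium anode supplying the two electrons. The closest known reaction type is the nickel-electrocatalytic decarboxylative alkenylation of redox-active esters with alkenyl iodides developed for all-E polyprenoid chains, with its thermal counterpart that uses alkenylzinc reagents. No ring is closed and no stereocentre is formed; C2 and C24' are remote and stay untouched. The step needs retention of the E geometry at C3'=C4', which the configurationally stable alkenylnickel intermediate should secure because iodine is replaced with retention, and cross-coupling over homocoupling, which is favoured by the excess of 16 and by matched rates of oxidative addition and radical generation at the silver-modified cathode. Side reactions of the radical are suppressed by the substrate itself: C5' is homoallylic, so the radical is neither allylically delocalised nor able to cyclise (only three- or four-membered rings, or a seven-membered ring across an E alkene, are within reach), and both O–H groups, above all the hydrogen-atom-donating chromanol, are silylated.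

Step 22
Reactants: 30 bis-silyl ether of the target
Product: 31 (2S)-2-[(3E,7E,11E,15E,19E,22E,24S,27E)-24-hydroxy-4,8,12,16,20,24,28,32-octamethyltritriaconta-3,7,11,15,19,22,27,31-octaen-1-yl]-2,7,8-trimethylchroman-6-ol
Conditions: Bu4NF (4 equiv), AcOH (4 equiv), degassed THF, 0 → 40 °C, Ar
Reagents that add atoms: none
Why: Buffered fluoride desilylation should cleave the aryl and the tertiary silyl ether in one operation without acid, which the tertiary allylic alcohol and the skipped diene would not tolerate, and without free base and air, which would oxidise the chromanol.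

**Compound list**

1 | (2E,6E)-farnesol | CC(C)=CCC/C(C)=C/CC/C(C)=C/CO | starting material
2 | (2S,3S)-2,3-epoxyfarnesol, [(2S,3S)-3-[(3E)-4,8-dimethylnona-3,7-dien-1-yl]-3-methyloxiran-2-yl]methanol | CC(C)=CCC/C(C)=C/CC[C@]1(C)O[C@H]1CO | intermediate
3 | (2S,3R)-3-(chloromethyl)-2-[(3E)-4,8-dimethylnona-3,7-dien-1-yl]-2-methyloxirane | CC(C)=CCC/C(C)=C/CC[C@]1(C)O[C@H]1CCl | intermediate
4 | (3S,6E)-3,7,11-trimethyldodeca-6,10-dien-1-yn-3-ol | CC(C)=CCC/C(C)=C/CC[C@](C)(O)C#C | intermediate
5 | triethyl{[(3S,6E)-3,7,11-trimethyldodeca-6,10-dien-1-yn-3-yl]oxy}silane | CC(C)=CCC/C(C)=C/CC[C@](C)(O[Si](CC)(CC)CC)C#C | intermediate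
6 | (2E,6E,10E)-geranylgeraniol | CC(C)=CCC/C(C)=C/CC/C(C)=C/CC/C(C)=C/CO | starting material
7 | (2E,6E,10E)-geranylgeranyl bromide | CC(C)=CCC/C(C)=C/CC/C(C)=C/CC/C(C)=C/CBr | intermediate
8 | methyl acetate | COC(C)=O | starting material
9 | lithium enolate of methyl acetate (lithium 1-methoxyethen-1-olate) | [Li]OC(=C)OC | intermediate (not isolated)
10 | methyl (4E,8E,12E)-5,9,13,17-tetramethyloctadeca-4,8,12,16-tetraenoate | CC(C)=CCC/C(C)=C/CC/C(C)=C/CC/C(C)=C/CCC(=O)OC | intermediate
11 | methyl (4E,8E,12E,16E)-18-hydroxy-5,9,13,17-tetramethyloctadeca-4,8,12,16-tetraenoate | OC/C(C)=C/CC/C(C)=C/CC/C(C)=C/CC/C(C)=C/CCC(=O)OC | intermediate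
12 | methyl (4E,8E,12E,16E)-18-bromo-5,9,13,17-tetramethyloctadeca-4,8,12,16-tetraenoate | BrC/C(C)=C/CC/C(C)=C/CC/C(C)=C/CC/C(C)=C/CCC(=O)OC | intermediate
13 | chlorobis(cyclopentadienyl)[(1E,3S,6E)-3,7,11-trimethyl-3-[(triethylsilyl)oxy]dodeca-1,6,10-trien-1-yl]zirconium | CC(C)=CCC/C(C)=C/CC[C@](C)(O[Si](CC)(CC)CC)/C=C/[Zr](Cl)(C1C=CC=C1)C1C=CC=C1 | intermediate (not isolated)
14 | methyl (4E,8E,12E,16E,19E,21S,24E)-5,9,13,17,21,25,29-heptamethyl-21-[(triethylsilyl)oxy]triaconta-4,8,12,16,19,24,28-heptaenoate | CC(C)=CCC/C(C)=C/CC[C@](C)(O[Si](CC)(CC)CC)/C=C/C/C(C)=C/CC/C(C)=C/CC/C(C)=C/CC/C(C)=C/CCC(=O)OC | intermediate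
15 | (4E,8E,12E,16E,19E,21S,24E)-5,9,13,17,21,25,29-heptamethyl-21-[(triethylsilyl)oxy]triaconta-4,8,12,16,19,24,28-heptaenoic acid | CC(C)=CCC/C(C)=C/CC[C@](C)(O[Si](CC)(CC)CC)/C=C/C/C(C)=C/CC/C(C)=C/CC/C(C)=C/CC/C(C)=C/CCC(=O)O | intermediate
16 | 1,3-dioxoisoindolin-2-yl ester of acid 15 | CC(C)=CCC/C(C)=C/CC[C@](C)(O[Si](CC)(CC)CC)/C=C/C/C(C)=C/CC/C(C)=C/CC/C(C)=C/CC/C(C)=C/CCC(=O)ON1C(=O)c2ccccc2C1=O | intermediate
17 | 2,3-dimethylhydroquinone (2,3-dimethylbenzene-1,4-diol) | Cc1c(O)ccc(O)c1C | starting material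
18 | methyl vinyl ketone (but-3-en-2-one) | C=CC(C)=O | starting material
19 | rac-2-methoxy-2,7,8-trimethylchroman-6-ol | COC1(C)CCc2cc(O)c(C)c(C)c2O1 | intermediate
20 | rac-[(2-methoxy-2,7,8-trimethylchroman-6-yl)oxy]tri(propan-2-yl)silane | COC1(C)CCc2cc(O[Si](C(C)C)(C(C)C)C(C)C)c(C)c(C)c2O1 | intermediate
21 | rac-2,7,8-trimethyl-6-[(triisopropylsilyl)oxy]chroman-2-ol | CC1(O)CCc2cc(O[Si](C(C)C)(C(C)C)C(C)C)c(C)c(C)c2O1 | intermediate
22 | 2,3-dimethyl-6-(3-methylbut-3-en-1-yl)-4-[(triisopropylsilyl)oxy]phenol | C=C(C)CCc1cc(O[Si](C(C)C)(C(C)C)C(C)C)c(C)c(C)c1O | intermediate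
23 | methyl 2-[(2R)-2,7,8-trimethyl-6-[(triisopropylsilyl)oxy]chroman-2-yl]acetate | COC(=O)C[C@@]1(C)CCc2cc(O[Si](C(C)C)(C(C)C)C(C)C)c(C)c(C)c2O1 | intermediate
24 | 2-[(2R)-2,7,8-trimethyl-6-[(triisopropylsilyl)oxy]chroman-2-yl]ethan-1-ol | OCC[C@@]1(C)CCc2cc(O[Si](C(C)C)(C(C)C)C(C)C)c(C)c(C)c2O1 | intermediate
25 | {[(2R)-2-(2-iodoethyl)-2,7,8-trimethylchroman-6-yl]oxy}tri(propan-2-yl)silane | ICC[C@@]1(C)CCc2cc(O[Si](C(C)C)(C(C)C)C(C)C)c(C)c(C)c2O1 | intermediate
26 | 1-propynyllithium | [Li]C#CC | starting material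
27 | {[(2S)-2,7,8-trimethyl-2-(pent-3-yn-1-yl)chroman-6-yl]oxy}tri(propan-2-yl)silane | CC#CCC[C@@]1(C)CCc2cc(O[Si](C(C)C)(C(C)C)C(C)C)c(C)c(C)c2O1 | intermediate
28 | chlorobis(cyclopentadienyl)[(2E)-5-[(2S)-2,7,8-trimethyl-6-[(triisopropylsilyl)oxy]chroman-2-yl]pent-2-en-2-yl]zirconium | Cl[Zr](C1C=CC=C1)(C1C=CC=C1)/C(C)=C/CC[C@@]1(C)CCc2cc(O[Si](C(C)C)(C(C)C)C(C)C)c(C)c(C)c2O1 | intermediate (not isolated)
29 | {[(2S)-2-[(3E)-4-iodopent-3-en-1-yl]-2,7,8-trimethylchroman-6-yl]oxy}tri(propan-2-yl)silane | I/C(C)=C/CC[C@@]1(C)CCc2cc(O[Si](C(C)C)(C(C)C)C(C)C)c(C)c(C)c2O1 | intermediate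
30 | bis-silyl ether of the target (24'-O-triethylsilyl, 6-O-triisopropylsilyl) | CC(C)=CCC/C(C)=C/CC[C@](C)(O[Si](CC)(CC)CC)/C=C/C/C(C)=C/CC/C(C)=C/CC/C(C)=C/CC/C(C)=C/CC/C(C)=C/CC[C@@]1(C)CCc2cc(O[Si](C(C)C)(C(C)C)C(C)C)c(C)c(C)c2O1 | intermediate
31 | (2S)-2-[(3E,7E,11E,15E,19E,22E,24S,27E)-24-hydroxy-4,8,12,16,20,24,28,32-octamethyltritriaconta-3,7,11,15,19,22,27,31-octaen-1-yl]-2,7,8-trimethylchroman-6-ol | CC(C)=CCC/C(C)=C/CC[C@](C)(O)/C=C/C/C(C)=C/CC/C(C)=C/CC/C(C)=C/CC/C(C)=C/CC/C(C)=C/CC[C@@]1(C)CCc2cc(O)c(C)c(C)c2O1 | target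

**Count and risks**

Total step count: 22. Longest linear sequence: 11 steps (steps 12 to 20, then 21 and 22).

Steps most likely to fail:

Step 21. The coupling may suffer reductive loss of iodine from 29, dimerisation or reduction of the C5' radical, or partial loss of the C3'=C4' geometry at the alkenylnickel stage. The fallback changes the polarity to a two-electron Negishi coupling and sets out from acid 15. Carbodiimide coupling of 15 with 2-mercaptopyridine N-oxide gives the thiohydroxamate ester F1. Visible-light irradiation of F1 with CHI3 (Barton decarboxylative iodination) gives the homoallylic iodide F2, the C36 chain of 15 with iodine in place of CO2H. LiCl-promoted insertion of zinc dust into F2 gives the alkylzinc iodide F3, and Pd(PPh3)4-catalysed coupling of F3 with 29 in THF/DMF comes back to the route at 30.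

Step 7. The oxidation may lack site selectivity (attack at the internal trisubstituted alkenes) and may run on to the enal. The fallback replaces the direct C–H oxidation by degradation and rebuilding of the chain end and sets out from 10. NBS in aqueous THF should form the terminal bromohydrin F4 selectively, and K2CO3 in MeOH closes it to the terminal epoxide F5. H5IO6 cleaves F5 to the trisnor aldehyde F6. E-selective Wittig reaction of F6 with 2-(triphenylphosphoranylidene)propanal gives the enal F7, and NaBH4/CeCl3·7H2O reduction of F7 comes back to the route at 11.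

Step 16. Enantiofacial selectivity may be poor on this arene, which lacks the substituent next to the tether, and the electron-rich phenol may be oxidised by benzoquinone. The fallback gives up catalyst control for resolution and sets out from 21. Horner–Wadsworth–Emmons reaction with trimethyl phosphonoacetate and NaH in THF gives the open-chain enoate F8, which closes in the same flask by oxa-Michael addition of the phenoxide to the racemic chroman-2-acetate F9. Preparative chromatography of F9 on a chiral stationary phase comes back to the route at 23, and the (S)-ester F10 is set aside.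

Further compounds
F1 | step 21 | 2-thioxopyridin-1(2H)-yl ester of acid 15 | CC(C)=CCC/C(C)=C/CC[C@](C)(O[Si](CC)(CC)CC)/C=C/C/C(C)=C/CC/C(C)=C/CC/C(C)=C/CC/C(C)=C/CCC(=O)ON1C=CC=CC1=S
F2 | step 21 | homoallylic iodide, the C36 chain of 15 with I in place of CO2H | CC(C)=CCC/C(C)=C/CC[C@](C)(O[Si](CC)(CC)CC)/C=C/C/C(C)=C/CC/C(C)=C/CC/C(C)=C/CC/C(C)=C/CCI
F3 | step 21 | alkylzinc iodide from F2 | CC(C)=CCC/C(C)=C/CC[C@](C)(O[Si](CC)(CC)CC)/C=C/C/C(C)=C/CC/C(C)=C/CC/C(C)=C/CC/C(C)=C/CC[Zn]I
F4 | step 7 | methyl (4E,8E,12E)-16-bromo-17-hydroxy-5,9,13,17-tetramethyloctadeca-4,8,12-trienoate (racemic) | CC(C)(O)C(Br)CC/C(C)=C/CC/C(C)=C/CC/C(C)=C/CCC(=O)OC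
F5 | step 7 | methyl (4E,8E,12E)-15-(3,3-dimethyloxiran-2-yl)-5,9,13-trimethylpentadeca-4,8,12-trienoate (racemic) | CC1(C)OC1CC/C(C)=C/CC/C(C)=C/CC/C(C)=C/CCC(=O)OC
F6 | step 7 | methyl (4E,8E,12E)-5,9,13-trimethyl-16-oxohexadeca-4,8,12-trienoate | O=CCC/C(C)=C/CC/C(C)=C/CC/C(C)=C/CCC(=O)OC
F7 | step 7 | methyl (4E,8E,12E,16E)-5,9,13,17-tetramethyl-18-oxooctadeca-4,8,12,16-tetraenoate | O=C/C(C)=C/CC/C(C)=C/CC/C(C)=C/CC/C(C)=C/CCC(=O)OC
F8 | step 16 | methyl 5-[2-hydroxy-3,4-dimethyl-5-[(triisopropylsilyl)oxy]phenyl]-3-methylpent-2-enoate (E/Z mixture) | COC(=O)C=C(C)CCc1cc(O[Si](C(C)C)(C(C)C)C(C)C)c(C)c(C)c1O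
F9 | step 16 | rac-methyl 2-[2,7,8-trimethyl-6-[(triisopropylsilyl)oxy]chroman-2-yl]acetate | COC(=O)CC1(C)CCc2cc(O[Si](C(C)C)(C(C)C)C(C)C)c(C)c(C)c2O1
F10 | step 16 | methyl 2-[(2S)-2,7,8-trimethyl-6-[(triisopropylsilyl)oxy]chroman-2-yl]acetate | COC(=O)C[C@]1(C)CCc2cc(O[Si](C(C)C)(C(C)C)C(C)C)c(C)c(C)c2O1
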